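Assumption: the target SMILES has no stereodescriptor and no stereocentre, and the ring A–ring D axis (three small ortho hydroxyls) is taken as freely rotating, so there is no enantiomer to control.

**Retrosynthetic overview**
1. Last step: the target comes from its penta-O-methyl form (four aryl methyl ethers, one methyl ester) by global O-demethylation, with no skeletal change.
2. Ring C: disconnect C4–C4a (Friedel–Crafts acylation of a β-aryloxycinnamate). Ring A is symmetric about the biaryl axis at that stage, so closure can only give the 6-aryl flavone.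
3. Key disconnection: the ring A carbon–oxygen bond C8a–O1, made by oxidative copper coupling of an aryl boronate with the enol oxygen of ethyl 4-methoxybenzoylacetate (which carries ring B and C2–C4). The boron sits on the one unhindered C–H of ring A, para to the biaryl bond.
4. Biaryl (ring A–ring D): Suzuki coupling of 2,6-dimethoxyphenylboronic acid with methyl 3-bromo-4-methoxybenzoate.
5. Ring order: rings A and D are bought and joined first, ring B is attached through oxygen second, ring C is the only ring built and is closed last, before deprotection.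

**Route**

Step 1
Reactants: 1 (2,6-dimethoxyphenyl)boronic acid (1.5 equiv); 2 methyl 3-bromo-4-methoxybenzoate
Product: 3 methyl 3-(2,6-dimethoxyphenyl)-4-methoxybenzoate
Conditions: Pd(OAc)2 (2 mol%), SPhos (4 mol%), K3PO4 (3 equiv), toluene/H2O 10:1, 90 °C, 12 h
Reagents that add atoms: none
Why: Suzuki–Miyaura coupling; the bulky electron-rich biarylphosphine handles tri-ortho-substituted biaryls, the excess of boronic acid covers protodeboronation, and the methyl ester survives the mild phosphate base.

Step 2
Reactants: 3 methyl 3-(2,6-dimethoxyphenyl)-4-methoxybenzoate; 4 bis(pinacolato)diboron (1.0 equiv); 5 ethyl 3-(4-methoxyphenyl)-3-oxopropanoate (2 equiv)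
Product: 7 ethyl (Z)-3-{3,5-dimethoxy-4-[2-methoxy-5-(methoxycarbonyl)phenyl]phenoxy}-3-(4-methoxyphenyl)prop-2-enoate (ester and aryloxy groups cis on the double bond), via aryl pinacol boronate 6 (not isolated)
Conditions: [Ir(OMe)(cod)]2 (1.5 mol%; cod = 1,5-cyclooctadiene), 4,4′-di-tert-butyl-2,2′-bipyridine (3 mol%), THF, 80 °C, 16 h; evaporate volatiles; then Cu(OAc)2 (20 mol%), B(OH)3 (2 equiv), pyridine (2 equiv), 4 Å MS, MeCN, O2 (1 atm), 60 °C, 24 h
Reagents that add atoms: none
Why: Proposed new method: the sterically governed iridium C–H borylation (known) puts boron on the only ring A C–H without an ortho substituent, and the new part is an oxidative copper coupling of that boronate with the enol O–H of the β-keto ester, whose acidity is close to that of a phenol: the enol binds divalent copper as an O,O-chelate, the aryl group transfers from boron, oxidation to trivalent copper is followed by C–O reductive elimination at the ketone-derived oxygen (arylation at the ester oxygen would give a high-energy ketene acetal, and the central carbon is held away from the aryl group in the chelate), and the chelate geometry delivers the Z enol ether with ester and aryloxy cis, as ring closure needs; the closest known reaction type is the Chan–Lam–Evans etherification of phenols with arylboron reagents run in sequence after an iridium borylation, which has not been shown for acyclic β-keto ester enols.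

Step 3
Reactants: 7 ethyl (Z)-3-{3,5-dimethoxy-4-[2-methoxy-5-(methoxycarbonyl)phenyl]phenoxy}-3-(4-methoxyphenyl)prop-2-enoate
Product: 8 methyl 3-[5,7-dimethoxy-2-(4-methoxyphenyl)-4-oxo-4H-chromen-6-yl]-4-methoxybenzoate
Conditions: P2O5/MeSO3H (1:10 w/w, Eaton's reagent) as solvent, 50 °C, 3 h; pour onto ice
Reagents that add atoms: none
Why: Intramolecular Friedel–Crafts acylation (the Ruhemann-type chromone closure, oxygen counterpart of the Gould–Jacobs quinolone cyclisation): the ester carbonyl cis to the aryloxy group acylates an ortho carbon of ring A that is activated by one ortho and one para methoxy group, and since both ortho carbons are equivalent only the 6-aryl-5,7-dimethoxyflavone can form; any E isomer equilibrates in the acid by C-protonation.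

Step 4
Reactants: 8 methyl 3-[5,7-dimethoxy-2-(4-methoxyphenyl)-4-oxo-4H-chromen-6-yl]-4-methoxybenzoate
Product: 9 4-hydroxy-3-[5,7-dihydroxy-2-(4-hydroxyphenyl)-4-oxo-4H-chromen-6-yl]benzoic acid
Conditions: BBr3 (15 equiv), CH2Cl2, −78 °C to rt, 24 h; H2O quench at 0 °C
Reagents that add atoms: none
Why: Boron tribromide O-demethylation: complexation and bromide attack at methyl cleave the four aryl methyl ethers and, with excess reagent at room temperature, the methyl ester by the same alkyl–oxygen scission, while the aprotic conditions avoid acid-mediated opening and reclosure of ring C (6-aryl to 8-aryl isomerisation); no stereocentre is involved.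

**Compound list**
1 | (2,6-dimethoxyphenyl)boronic acid | COc1cccc(OC)c1B(O)O | starting material
2 | methyl 3-bromo-4-methoxybenzoate | COC(=O)c1ccc(OC)c(Br)c1 | starting material
3 | methyl 3-(2,6-dimethoxyphenyl)-4-methoxybenzoate | COC(=O)c1ccc(OC)c(-c2c(OC)cccc2OC)c1 | intermediate
4 | bis(pinacolato)diboron | CC1(C)OB(OC1(C)C)B1OC(C)(C)C(C)(C)O1 | starting material
5 | ethyl 3-(4-methoxyphenyl)-3-oxopropanoate | CCOC(=O)CC(=O)c1ccc(OC)cc1 | starting material
6 | methyl 3-[2,6-dimethoxy-4-(4,4,5,5-tetramethyl-1,3,2-dioxaborolan-2-yl)phenyl]-4-methoxybenzoate | COC(=O)c1ccc(OC)c(-c2c(OC)cc(B3OC(C)(C)C(C)(C)O3)cc2OC)c1 | intermediate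
7 | ethyl (Z)-3-{3,5-dimethoxy-4-[2-methoxy-5-(methoxycarbonyl)phenyl]phenoxy}-3-(4-methoxyphenyl)prop-2-enoate | CCOC(=O)/C=C(\Oc1cc(OC)c(-c2cc(C(=O)OC)ccc2OC)c(OC)c1)c1ccc(OC)cc1 | intermediate
8 | methyl 3-[5,7-dimethoxy-2-(4-methoxyphenyl)-4-oxo-4H-chromen-6-yl]-4-methoxybenzoate | COC(=O)c1ccc(OC)c(-c2c(OC)cc3oc(-c4ccc(OC)cc4)cc(=O)c3c2OC)c1 | intermediate
9 | 4-hydroxy-3-[5,7-dihydroxy-2-(4-hydroxyphenyl)-4-oxo-4H-chromen-6-yl]benzoic acid | O=C(O)c1ccc(O)c(-c2c(O)cc3oc(-c4ccc(O)cc4)cc(=O)c3c2O)c1 | target

**Step count and risks**
Total steps: 4. Longest linear sequence: 4 steps (1/2 → 3 → 7 → 8 → 9).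

Steps most likely to fail:

Step 2 (the proposed new coupling). The copper stage may give C-arylation of the keto ester, oxidative degradation of the keto ester, or simple hydroxylation of the boronate. The fallback uses known chemistry, sets out from 3 and comes back at 7. Borylate 3 with 4 as before to boronate 6, then oxidise the C–B bond in the same flask with KHSO5 (acetone/H2O, rt) to the phenol methyl 3-(4-hydroxy-2,6-dimethoxyphenyl)-4-methoxybenzoate F1; this is the established one-pot borylation/oxidation route to phenols. Then add F1 through oxygen to bought ethyl 3-(4-methoxyphenyl)prop-2-ynoate (CCOC(=O)C#Cc1ccc(OC)cc1; K2CO3, DMF, 80 °C), a base-mediated oxa-Michael addition of a phenoxide to an aryl propiolate. Anti addition gives 7, accompanied by some ethyl (E)-3-{3,5-dimethoxy-4-[2-methoxy-5-(methoxycarbonyl)phenyl]phenoxy}-3-(4-methoxyphenyl)prop-2-enoate F2. Both isomers go into step 3, where the acid equilibrates them.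

Step 3. The protonated ester may acylate too slowly, and the enol ether may be cleaved or ring A sulfonylated in the hot acid. The fallback sets out from 7 and comes back at 8. Saponify both esters of 7 (LiOH, THF/H2O, 40 °C) to the diacid (Z)-3-[4-(5-carboxy-2-methoxyphenyl)-3,5-dimethoxyphenoxy]-3-(4-methoxyphenyl)prop-2-enoic acid F3. Close ring C from the free acid through its mixed trifluoroacetic anhydride ((CF3CO)2O, CH2Cl2, 0 °C to rt), a milder acylating species that needs no strong protic acid. Quenching with methanol turns the remaining aroyl trifluoroacetate into the methyl ester and gives 8.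

Step 4. The methyl ester may survive BBr3 or cleave only in part, leaving mixtures of polar products. The fallback sets out from 8 and comes back at 9. Separate the two deprotections: hydrolyse the ester first with LiOH (THF/MeOH/H2O, 40 °C), while it is still an ordinary 4-methoxybenzoate and the flavone ether tolerates base, to 3-[5,7-dimethoxy-2-(4-methoxyphenyl)-4-oxo-4H-chromen-6-yl]-4-methoxybenzoic acid F4. Then cleave only the four aryl methyl ethers of F4 with BBr3 (CH2Cl2, −78 °C to rt) to reach 9.

**Further compounds**
F1 | step 2 | methyl 3-(4-hydroxy-2,6-dimethoxyphenyl)-4-methoxybenzoate | COC(=O)c1ccc(OC)c(-c2c(OC)cc(O)cc2OC)c1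
F2 | step 2 | ethyl (E)-3-{3,5-dimethoxy-4-[2-methoxy-5-(methoxycarbonyl)phenyl]phenoxy}-3-(4-methoxyphenyl)prop-2-enoate | CCOC(=O)/C=C(/Oc1cc(OC)c(-c2cc(C(=O)OC)ccc2OC)c(OC)c1)c1ccc(OC)cc1
F3 | step 3 | (Z)-3-[4-(5-carboxy-2-methoxyphenyl)-3,5-dimethoxyphenoxy]-3-(4-methoxyphenyl)prop-2-enoic acid | OC(=O)/C=C(\Oc1cc(OC)c(-c2cc(C(=O)O)ccc2OC)c(OC)c1)c1ccc(OC)cc1
F4 | step 4 | 3-[5,7-dimethoxy-2-(4-methoxyphenyl)-4-oxo-4H-chromen-6-yl]-4-methoxybenzoic acid | OC(=O)c1ccc(OC)c(-c2c(OC)cc3oc(-c4ccc(OC)cc4)cc(=O)c3c2OC)c1
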